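**Strategy.** The isoflavanone is cut at C4–C4a and C3–C1'. C3 and C4 are neighbouring carbons that carry ring B and ring A, with the C2 oxymethylene on C3, so the core is an allylic ether whose alkene has been arylated at both ends. One palladium-catalysed enantioselective conjunctive cross-coupling joins the ring A aryllithium, an (E)-3-silyloxypropenyl boronic ester and the ring B aryl bromide, forming both C–C bonds and both stereocentres without closing a ring. Its precursor is the lithium boronate of the bis-SEM ring A aryllithium and the alkenyl boronate, which carries the hindered mac diol in place of pinacol to suppress direct Suzuki coupling. Boron later becomes the C4 oxygen.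

Key step: step 6

Remark: "mac" denotes the cyclic boronic ester of cis-1,2-dimethyl-1,2-dihydroacenaphthylene-1,2-diol. The (Sp,Sp) antipode of the ligand is assumed to give the (1R,2S) series; its mirror image would be used if a trial coupling showed the opposite sense.

Step 1
Reactants: 1 5-methoxyresorcinol
Product: 2 1-methoxy-3,5-bis{[2-(trimethylsilyl)ethoxy]methoxy}benzene
Conditions: NaH, SEMCl, DMF, 0 °C → rt
Reagents that add atoms: 2-(trimethylsilyl)ethoxymethyl chloride (SEMCl), C[Si](C)(C)CCOCCl
Why: Williamson-type O-alkylation of the two equivalent sodium phenoxides; the SEM acetals later direct the ortho-lithiation, resist base and peroxide, and are removable by fluoride without acid.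

Step 2
Reactants: 3 4-bromo-3-methoxyphenol, 4 3-chloro-3-methylbut-1-yne
Product: 5 1-bromo-2-methoxy-4-[(2-methylbut-3-yn-2-yl)oxy]benzene
Conditions: K2CO3, KI (cat.), CuI (cat.), acetone, reflux
Reagents that add atoms: none
Why: Copper-assisted Williamson-type O-alkylation of the phenoxide by the tertiary propargylic chloride gives the aryl 1,1-dimethylpropargyl ether; the bromine is already in place in 3, so no electrophilic bromination is needed once the halogen-sensitive chromene alkene exists.

Step 3
Reactants: 5 1-bromo-2-methoxy-4-[(2-methylbut-3-yn-2-yl)oxy]benzene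
Product: 6 6-bromo-7-methoxy-2,2-dimethyl-2H-chromene
Conditions: N,N-diethylaniline, 180 °C
Reagents that add atoms: none
Why: Aromatic propargyl Claisen rearrangement to the ortho-allenyl phenol, 1,5-hydrogen shift and oxa-6π electrocyclisation build the 2,2-dimethylchromene; the rearrangement should go to the ortho carbon para to the methoxy group, because the other ortho carbon lies between two oxygens and is shielded by the methoxy methyl, which the neighbouring bromine turns toward it.

Step 4
Reactants: 7 acenaphthylene-1,2-dione (acenaphthoquinone)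
Product: 8 cis-1,2-dimethyl-1,2-dihydroacenaphthylene-1,2-diol (mac diol, meso)
Conditions: AlMe3, toluene, 0 °C → rt; then 1 M HCl; recrystallisation
Reagents that add atoms: trimethylaluminium (AlMe3), C[Al](C)C
Why: Double 1,2-addition of methyl to the 1,2-diketone; the second methyl is expected to enter anti to the aluminium alkoxide and give mainly the cis (meso) diol, the only isomer able to chelate boron, which is purified by recrystallisation.

Step 5
Reactants: 9 tert-butyldimethyl(prop-2-yn-1-yloxy)silane, 8 cis-1,2-dimethyl-1,2-dihydroacenaphthylene-1,2-diol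
Product: 11 (E)-tert-butyldimethyl{[3-(mac-boryl)prop-2-en-1-yl]oxy}silane, via catechol alkenylboronate 10 (not isolated)
Conditions: catecholborane, Cy2BH (cat.), THF, rt; then 8, rt
Reagents that add atoms: catecholborane, [H]B1Oc2ccccc2O1
Why: Dialkylborane-catalysed syn hydroboration of the terminal alkyne places boron on the terminal carbon and gives the (E)-alkenyl boronate, whose labile catechol ester is then exchanged for the chelating tertiary diol 8 (boronic ester transesterification).

Step 6
Reactants: 2 1-methoxy-3,5-bis{[2-(trimethylsilyl)ethoxy]methoxy}benzene, 11 (E)-tert-butyldimethyl{[3-(mac-boryl)prop-2-en-1-yl]oxy}silane, 6 6-bromo-7-methoxy-2,2-dimethyl-2H-chromene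
Product: 14 (1R,2S)-configured benzylic mac boronate of the 1-(ring A aryl)-2-(ring B aryl)-3-silyloxypropyl chain, via ring A aryllithium 12 (not isolated), via lithium boronate complex 13 (not isolated)
Conditions: n-BuLi (0.95 equiv), THF, 0 °C; 11, −78 °C → rt; then 6, Pd(OAc)2 (cat.), (Sp,Sp)-MandyPhos (C52H50FeN2P2, 1,1'-bis(diphenylphosphino)-2,2'-bis[(R)-(dimethylamino)(phenyl)methyl]ferrocene, cat.), KOTf (CF3SO3K), THF, 60 °C
Reagents that add atoms: none
Why: Directed ortho-lithiation of 2 between its two SEM-oxy groups gives 12, which adds to boron of 11 to form the four-coordinate boronate 13; oxidative addition of 6 to zerovalent palladium gives an arylpalladium bromide (divalent palladium), KOTf removes bromide as KBr, and the cationic arylpalladium binds the alkene of 13 and triggers a 1,2-metalate shift of ring A from boron to the α-carbon anti to palladium, after which reductive elimination joins ring B to the β-carbon with retention. The closest known reaction type is the palladium/MandyPhos-catalysed enantioselective conjunctive cross-coupling of β-substituted alkenyl boron ate complexes with aryl electrophiles. No ring is closed. The ring B carbon (C3 of the target, S) is set by the chiral bisphosphine, which selects the alkene face bound by palladium, and the boron-bearing carbon (C4, R) follows from anti addition across the (E)-alkene. The step needs the metalate shift to outrun direct boron-to-palladium transfer of the alkenyl group (Suzuki coupling), which the hindered mac diol and the electron-rich migrating aryl group secure; the slight deficit of n-BuLi keeps butyl groups out of the boronate.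

Step 7
Reactants: 14 (1R,2S)-configured benzylic mac boronate
Product: 15 (1R,2S)-3-(tert-butyldimethylsilyloxy)-2-(7-methoxy-2,2-dimethyl-2H-chromen-6-yl)-1-(4-methoxy-2,6-bis{[2-(trimethylsilyl)ethoxy]methoxy}phenyl)propan-1-ol
Conditions: 3 M NaOH, 30% H2O2, THF, 0 °C → rt
Reagents that add atoms: hydrogen peroxide, OO
Why: Boronate oxidation by hydroperoxide with 1,2-shift of carbon from boron to oxygen goes with retention, so C1 stays (R); silyl ethers, SEM acetals and the electron-rich chromene alkene are inert to alkaline peroxide.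

Step 8
Reactants: 15 (1R,2S)-configured silyl-protected benzylic alcohol
Product: 16 (1R,2S)-1-(2,6-dihydroxy-4-methoxyphenyl)-2-(7-methoxy-2,2-dimethyl-2H-chromen-6-yl)propane-1,3-diol
Conditions: TBAF (excess), DMPU/THF, 4 Å MS, 50 °C; aq. NH4Cl
Reagents that add atoms: none
Why: Fluoride-induced desilylation cleaves the TBS ether directly and fragments each SEM group to fluorotrimethylsilane, ethene, formaldehyde and the phenoxide; the basic, acid-free conditions spare the ionisable benzylic alcohol and the chromene and touch no stereocentre.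

Step 9
Reactants: 16 (1R,2S)-1-(2,6-dihydroxy-4-methoxyphenyl)-2-(7-methoxy-2,2-dimethyl-2H-chromen-6-yl)propane-1,3-diol
Product: 17 (3S,4R)-7-methoxy-3-(7-methoxy-2,2-dimethyl-2H-chromen-6-yl)chromane-4,5-diol
Conditions: PPh3, DIAD, THF, 0 °C → rt
Reagents that add atoms: none
Why: Mitsunobu etherification activates the primary alcohol in preference to the hindered secondary benzylic one and a neighbouring phenol displaces it in a 6-exo-tet SN2 closure of O1–C2; the two phenols are equivalent by rotation of ring A and neither stereocentre takes part.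

Step 10
Reactants: 17 (3S,4R)-7-methoxy-3-(7-methoxy-2,2-dimethyl-2H-chromen-6-yl)chromane-4,5-diol
Product: 18 (3S)-5-hydroxy-7-methoxy-3-(7-methoxy-2,2-dimethyl-2H-chromen-6-yl)chroman-4-one
Conditions: MnO2 (activated, excess), CH2Cl2, rt; filtration through Celite
Reagents that add atoms: none
Why: MnO2 oxidation of the benzylic alcohol under neutral, heterogeneous conditions removes the C4 stereocentre and leaves the base-labile C3 centre (S) untouched, the new carbonyl being hydrogen-bonded to the 5-hydroxyl.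

**Compound list**

1 | 5-methoxyresorcinol | COc1cc(O)cc(O)c1 | starting material
2 | 1-methoxy-3,5-bis{[2-(trimethylsilyl)ethoxy]methoxy}benzene | COc1cc(OCOCC[Si](C)(C)C)cc(OCOCC[Si](C)(C)C)c1 | intermediate
3 | 4-bromo-3-methoxyphenol | COc1cc(O)ccc1Br | starting material
4 | 3-chloro-3-methylbut-1-yne | CC(C)(Cl)C#C | starting material
5 | 1-bromo-2-methoxy-4-[(2-methylbut-3-yn-2-yl)oxy]benzene | COc1cc(OC(C)(C)C#C)ccc1Br | intermediate
6 | 6-bromo-7-methoxy-2,2-dimethyl-2H-chromene | COc1cc2OC(C)(C)C=Cc2cc1Br | intermediate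
7 | acenaphthylene-1,2-dione (acenaphthoquinone) | O=C1C(=O)c2cccc3cccc1c23 | starting material
8 | (1R,2S)-1,2-dimethyl-1,2-dihydroacenaphthylene-1,2-diol (cis, meso; mac diol) | O[C@]1(C)c2cccc3cccc(c23)[C@]1(C)O | intermediate
9 | tert-butyldimethyl(prop-2-yn-1-yloxy)silane | C#CCO[Si](C)(C)C(C)(C)C | starting material
10 | (E)-2-{3-[(tert-butyldimethylsilyl)oxy]prop-1-en-1-yl}-1,3,2-benzodioxaborole | CC(C)(C)[Si](C)(C)OC/C=C/B1Oc2ccccc2O1 | intermediate
11 | (E)-tert-butyldimethyl{[3-(mac-boryl)prop-2-en-1-yl]oxy}silane; mac-boryl = (6bR,9aS)-6b,9a-dimethyl-6b,9a-dihydroacenaphtho[1,2-d][1,3,2]dioxaborol-8-yl | CC(C)(C)[Si](C)(C)OC/C=C/B1O[C@]2(C)c3cccc4cccc(c34)[C@]2(C)O1 | intermediate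
12 | [4-methoxy-2,6-bis{[2-(trimethylsilyl)ethoxy]methoxy}phenyl]lithium | [Li]c1c(OCOCC[Si](C)(C)C)cc(OC)cc1OCOCC[Si](C)(C)C | intermediate
13 | lithium [(E)-3-(tert-butyldimethylsilyloxy)prop-1-en-1-yl][4-methoxy-2,6-bis{[2-(trimethylsilyl)ethoxy]methoxy}phenyl] mac borate (configuration at boron not defined) | [Li+].CC(C)(C)[Si](C)(C)OC/C=C/[B-]1(c2c(OCOCC[Si](C)(C)C)cc(OC)cc2OCOCC[Si](C)(C)C)O[C@]2(C)c3cccc4cccc(c34)[C@]2(C)O1 | intermediate
14 | mac boronate of (1R,2S)-3-(tert-butyldimethylsilyloxy)-2-(7-methoxy-2,2-dimethyl-2H-chromen-6-yl)-1-(4-methoxy-2,6-bis{[2-(trimethylsilyl)ethoxy]methoxy}phenyl)propyl, boron on C1 (C1 = C4 and C2 = C3 of the target) | CC(C)(C)[Si](C)(C)OC[C@H](c1cc2c(cc1OC)OC(C)(C)C=C2)[C@@H](B1O[C@]2(C)c3cccc4cccc(c34)[C@]2(C)O1)c1c(OCOCC[Si](C)(C)C)cc(OC)cc1OCOCC[Si](C)(C)C | intermediate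
15 | (1R,2S)-3-(tert-butyldimethylsilyloxy)-2-(7-methoxy-2,2-dimethyl-2H-chromen-6-yl)-1-(4-methoxy-2,6-bis{[2-(trimethylsilyl)ethoxy]methoxy}phenyl)propan-1-ol | CC(C)(C)[Si](C)(C)OC[C@H](c1cc2c(cc1OC)OC(C)(C)C=C2)[C@@H](O)c1c(OCOCC[Si](C)(C)C)cc(OC)cc1OCOCC[Si](C)(C)C | intermediate
16 | (1R,2S)-1-(2,6-dihydroxy-4-methoxyphenyl)-2-(7-methoxy-2,2-dimethyl-2H-chromen-6-yl)propane-1,3-diol | OC[C@H](c1cc2c(cc1OC)OC(C)(C)C=C2)[C@@H](O)c1c(O)cc(OC)cc1O | intermediate
17 | (3S,4R)-7-methoxy-3-(7-methoxy-2,2-dimethyl-2H-chromen-6-yl)chromane-4,5-diol (trans) | COc1cc(O)c2c(c1)OC[C@H](c1cc3c(cc1OC)OC(C)(C)C=C3)[C@H]2O | intermediate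
18 | (3S)-5-hydroxy-7-methoxy-3-(7-methoxy-2,2-dimethyl-2H-chromen-6-yl)chroman-4-one | COc1cc(O)c2c(c1)OC[C@H](c1cc3c(cc1OC)OC(C)(C)C=C3)C2=O | target

**Step count.** Total: 10 steps. Longest linear sequence: 7 steps (steps 2, 3, 6, 7, 8, 9, 10; the branch through steps 4 and 5 is equally long).

**Steps most likely to fail**

Step 6. The alkenyl group may pass directly from boron to palladium (Suzuki coupling) faster than the metalate shift. Boronate formation or migration of the doubly ortho-substituted aryl group may be slow, and facial selectivity may be insufficient. The fallback sets C3 and C4 by an Evans syn aldol reaction; it sets out from 2 and 6 and returns at 16.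
- Arene 2 is lithiated as in step 6 and quenched with DMF to give 4-methoxy-2,6-bis{[2-(trimethylsilyl)ethoxy]methoxy}benzaldehyde F1.
- Bromide 6 is coupled with the Reformatsky reagent BrZnCH2CO2Et (Pd2(dba)3, XPhos, THF, 60 °C; Negishi-type α-arylation) to give ethyl (7-methoxy-2,2-dimethyl-2H-chromen-6-yl)acetate F2.
- Saponification (LiOH, THF/H2O) gives (7-methoxy-2,2-dimethyl-2H-chromen-6-yl)acetic acid F3.
- Acylation of (R)-4-benzyloxazolidin-2-one through the pivaloyl mixed anhydride (PivCl, Et3N, LiCl, THF) gives (R)-4-benzyl-3-[(7-methoxy-2,2-dimethyl-2H-chromen-6-yl)acetyl]oxazolidin-2-one F4.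
- Boron aldol reaction of F4 with F1 (Bu2BOTf, iPr2NEt, CH2Cl2, −78 → 0 °C) should pass through the (Z)-enolate and a Zimmerman–Traxler chair to the (2R,3R) syn aldol adduct F5. It has the same relative and absolute configuration as 15.
- Reductive removal of the auxiliary (LiBH4, THF/MeOH, 0 °C) gives the (1R,2S)-bis-SEM propane-1,3-diol F6, which is desilylated under the conditions of step 8 to give 16.

Step 8. Cleavage of the aryl SEM acetals may stay incomplete. Once the phenoxides are free, the benzylic hydroxyl may be lost through an ortho-quinone methide, which would also endanger C3 by tautomerisation to the alkene. The fallback removes the protecting groups before boron is oxidised, while the benzylic carbon cannot ionise; it sets out from 14 and returns at 17.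
- HCl in MeOH/THF (0 → 40 °C) cleaves the TBS ether and both SEM acetals of 14 to give the (1R,2S)-configured mac boronate of the free diphenol and primary alcohol F7.
- Mitsunobu closure as in step 9 gives (3S,4R)-7-methoxy-3-(7-methoxy-2,2-dimethyl-2H-chromen-6-yl)-4-(mac-boryl)chroman-5-ol F8.
- Oxidation of the C–B bond as in step 7 (NaBO3·4H2O in THF/H2O may replace NaOH/H2O2 to spare the free phenol) gives 17 with retention.

Step 10. The electron-rich free phenol may be oxidised in competition with the alcohol. Configuration at C3 may erode by enolisation of the new ketone during a long reaction or chromatography. The fallback masks the phenol so that a fast homogeneous oxidant can be used; it sets out from 17 and returns at 18.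
- Phenol-selective silylation (TBSCl, imidazole, DMF, 0 °C) gives (3S,4R)-5-(tert-butyldimethylsilyloxy)-7-methoxy-3-(7-methoxy-2,2-dimethyl-2H-chromen-6-yl)chroman-4-ol F9.
- Dess–Martin oxidation (NaHCO3, CH2Cl2, 0 °C) gives (3S)-5-(tert-butyldimethylsilyloxy)-7-methoxy-3-(7-methoxy-2,2-dimethyl-2H-chromen-6-yl)chroman-4-one F10.
- Buffered fluoride (HF·pyridine, pyridine, THF, 0 °C) releases 18 without base.

Further compounds
F1 | step 6 | 4-methoxy-2,6-bis{[2-(trimethylsilyl)ethoxy]methoxy}benzaldehyde | O=Cc1c(OCOCC[Si](C)(C)C)cc(OC)cc1OCOCC[Si](C)(C)C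
F2 | step 6 | ethyl (7-methoxy-2,2-dimethyl-2H-chromen-6-yl)acetate | CCOC(=O)Cc1cc2C=CC(C)(C)Oc2cc1OC
F3 | step 6 | (7-methoxy-2,2-dimethyl-2H-chromen-6-yl)acetic acid | OC(=O)Cc1cc2C=CC(C)(C)Oc2cc1OC
F4 | step 6 | (R)-4-benzyl-3-[(7-methoxy-2,2-dimethyl-2H-chromen-6-yl)acetyl]oxazolidin-2-one | O=C(Cc1cc2C=CC(C)(C)Oc2cc1OC)N1[C@H](Cc2ccccc2)COC1=O
F5 | step 6 | (R)-4-benzyl-3-[(2R,3R)-3-hydroxy-2-(7-methoxy-2,2-dimethyl-2H-chromen-6-yl)-3-(4-methoxy-2,6-bis{[2-(trimethylsilyl)ethoxy]methoxy}phenyl)propanoyl]oxazolidin-2-one | O=C([C@H](c1cc2C=CC(C)(C)Oc2cc1OC)[C@@H](O)c1c(OCOCC[Si](C)(C)C)cc(OC)cc1OCOCC[Si](C)(C)C)N1[C@H](Cc2ccccc2)COC1=O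
F6 | step 6 | (1R,2S)-2-(7-methoxy-2,2-dimethyl-2H-chromen-6-yl)-1-(4-methoxy-2,6-bis{[2-(trimethylsilyl)ethoxy]methoxy}phenyl)propane-1,3-diol | OC[C@H](c1cc2C=CC(C)(C)Oc2cc1OC)[C@@H](O)c1c(OCOCC[Si](C)(C)C)cc(OC)cc1OCOCC[Si](C)(C)C
F7 | step 8 | 2-[(1R,2S)-3-hydroxy-1-(mac-boryl)-2-(7-methoxy-2,2-dimethyl-2H-chromen-6-yl)propyl]-5-methoxybenzene-1,3-diol | OC[C@H](c1cc2c(cc1OC)OC(C)(C)C=C2)[C@@H](B1O[C@]2(C)c3cccc4cccc(c34)[C@]2(C)O1)c1c(O)cc(OC)cc1O
F8 | step 8 | (3S,4R)-7-methoxy-3-(7-methoxy-2,2-dimethyl-2H-chromen-6-yl)-4-(mac-boryl)chroman-5-ol | COc1cc(O)c2c(c1)OC[C@H](c1cc3c(cc1OC)OC(C)(C)C=C3)[C@H]2B1O[C@]2(C)c3cccc4cccc(c34)[C@]2(C)O1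
F9 | step 10 | (3S,4R)-5-(tert-butyldimethylsilyloxy)-7-methoxy-3-(7-methoxy-2,2-dimethyl-2H-chromen-6-yl)chroman-4-ol | COc1cc(O[Si](C)(C)C(C)(C)C)c2c(c1)OC[C@H](c1cc3c(cc1OC)OC(C)(C)C=C3)[C@H]2O
F10 | step 10 | (3S)-5-(tert-butyldimethylsilyloxy)-7-methoxy-3-(7-methoxy-2,2-dimethyl-2H-chromen-6-yl)chroman-4-one | COc1cc(O[Si](C)(C)C(C)(C)C)c2c(c1)OC[C@H](c1cc3c(cc1OC)OC(C)(C)C=C3)C2=O
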